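**Retrosynthetic overview**

1. The last operation is acid removal of a tert-butyl ester and a 7,8-acetonide; before it, the C2 hydroxyl of the ten-membered lactone is acylated with mono-tert-butyl (2E,4E)-muconate. Locants: C1 lactone carbonyl, C2 acyloxy carbon, C3 and C4 methylenes, C5=C6 ring alkene, C7 and C8 diol carbons, C9 propyl-bearing carbinol.
2. The ring is disconnected at C4–C5, the bond between the ring methylene and the sp2 CH of the only ring alkene. The lactone opens to an acyclic ester in which C4 carries one extra carboxyl carbon as an N-acyloxyphthalimide and C5 is an (E)-alkenyl iodide; the forward step is a nickel-electrocatalysed decarboxylative C(sp3)–C(sp2) coupling of these two electrophilic carbons.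
3. Feature that allows it: C1–C4 (lactone C=O, oxygen-bearing C2, two CH2) plus the carbon lost as CO2 are the five carbons of (R)-2-hydroxyglutaric acid, so the C4 radical is latent in the γ-carboxyl of D-glutamic acid. C5 ends a 1,2-disubstituted alkene whose (E) geometry can be stored in a vinyl iodide, and the adjacent C7/C8 syn-diol, tied as a trans-dioxolane, bends the chain toward ring closure.
4. The acyclic ester comes from a C5–C12 alcohol and a C1–C4 acid. The alcohol is made from C2-symmetric D-threitol acetonide by iodo-olefination at one terminus and reagent-controlled allylation at the other; the acid is made from D-glutamic acid 5-methyl ester by diazotisation with retention.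
5. Order of rings: the dioxolane is bought with the threitol and kept as a temporary ring; the ten-membered lactone is the only ring made (step 13); the dioxolane is opened in the last step.

Key step: step 13

Remark: the target is read as (2R,5E,7R,8S,9S) by the locants above. (−)-2,3-O-Isopropylidene-D-threitol, D-glutamic acid 5-methyl ester, ethyl (E)-4-oxobut-2-enoate and tert-butyl diethylphosphonoacetate are taken as purchasable.

**Route**

Step 1
Reactants: 1 (4R,5R)-2,2-dimethyl-1,3-dioxolane-4,5-dimethanol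
Product: 2 [(4R,5R)-5-({[tert-butyl(dimethyl)silyl]oxy}methyl)-2,2-dimethyl-1,3-dioxolan-4-yl]methanol
Conditions: NaH (1.0 equiv), THF, 0 °C; TBSCl (1.0 equiv), 0 °C to rt
Reagents that add atoms: tert-butyldimethylsilyl chloride, CC(C)(C)[Si](C)(C)Cl
Why: O-silylation of the sparingly soluble monosodium alkoxide should stop after one silyl group, and because the diol is C2-symmetric only one mono-ether can form.

Step 2
Reactants: 2 [(4R,5R)-5-({[tert-butyl(dimethyl)silyl]oxy}methyl)-2,2-dimethyl-1,3-dioxolan-4-yl]methanol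
Product: 3 (4S,5R)-5-({[tert-butyl(dimethyl)silyl]oxy}methyl)-2,2-dimethyl-1,3-dioxolane-4-carbaldehyde
Conditions: TEMPO (10 mol %), PhI(OAc)2 (1.1 equiv), CH2Cl2, rt
Reagents that add atoms: none
Why: the TEMPO/PhI(OAc)2 oxoammonium oxidation should stop at the aldehyde, and the trans-4,5-disubstituted dioxolane is the thermodynamically preferred arrangement, so the α-centre should not epimerise.

Step 3
Reactants: 3 (4S,5R)-5-({[tert-butyl(dimethyl)silyl]oxy}methyl)-2,2-dimethyl-1,3-dioxolane-4-carbaldehyde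
Product: 4 tert-butyl({(4R,5R)-5-[(E)-2-iodoethenyl]-2,2-dimethyl-1,3-dioxolan-4-yl}methoxy)dimethylsilane
Conditions: CrCl2 (6 equiv), CHI3 (2 equiv), THF/1,4-dioxane, 0 °C to rt, dark
Reagents that add atoms: iodoform, IC(I)I
Why: Takai iodo-olefination, in which the geminal dichromium reagent from CHI3 and CrCl2 adds to the aldehyde and eliminates to give preferentially the (E)-iodoalkene without touching a stereocentre.

Step 4
Reactants: 4 tert-butyl({(4R,5R)-5-[(E)-2-iodoethenyl]-2,2-dimethyl-1,3-dioxolan-4-yl}methoxy)dimethylsilane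
Product: 5 {(4R,5R)-5-[(E)-2-iodoethenyl]-2,2-dimethyl-1,3-dioxolan-4-yl}methanol
Conditions: TBAF (1.1 equiv), THF, 0 °C
Reagents that add atoms: none
Why: fluoride-induced cleavage of the primary silyl ether should leave the acetonide and the iodoalkene untouched.

Step 5
Reactants: 5 {(4R,5R)-5-[(E)-2-iodoethenyl]-2,2-dimethyl-1,3-dioxolan-4-yl}methanol
Product: 6 (4S,5R)-5-[(E)-2-iodoethenyl]-2,2-dimethyl-1,3-dioxolane-4-carbaldehyde
Conditions: TEMPO (10 mol %), PhI(OAc)2 (1.1 equiv), CH2Cl2, rt
Reagents that add atoms: none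
Why: the same TEMPO/PhI(OAc)2 oxidation tolerates the iodoalkene and again gives the configurationally safe trans-dioxolane aldehyde.

Step 6
Reactants: 6 (4S,5R)-5-[(E)-2-iodoethenyl]-2,2-dimethyl-1,3-dioxolane-4-carbaldehyde
Product: 8 (1S)-1-{(4R,5R)-5-[(E)-2-iodoethenyl]-2,2-dimethyl-1,3-dioxolan-4-yl}but-3-en-1-ol, via borinate ester 7 (not isolated)
Conditions: (−)-Ipc2BOMe, allylmagnesium bromide, Et2O, −78 °C to rt; then 6, −78 °C; ethanolamine, rt
Reagents that add atoms: allylmagnesium bromide, C=CC[Mg]Br (the allyl group is passed on through B-allyldiisopinocampheylborane formed in the flask)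
Why: Brown asymmetric allylboration through a closed six-membered chair transition state, in which the reagent from (−)-Ipc2BOMe should attack the Si face of the aldehyde and so set the new carbinol centre (S), syn to the neighbouring dioxolane oxygen, under reagent control against the modest intrinsic anti preference of the α-alkoxy aldehyde.

Step 7
Reactants: 8 (1S)-1-{(4R,5R)-5-[(E)-2-iodoethenyl]-2,2-dimethyl-1,3-dioxolan-4-yl}but-3-en-1-ol
Product: 9 (1S)-1-{(4R,5R)-5-[(E)-2-iodoethenyl]-2,2-dimethyl-1,3-dioxolan-4-yl}butan-1-ol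
Conditions: 2-nitrobenzenesulfonylhydrazide (3 equiv), Et3N, CH2Cl2, rt
Reagents that add atoms: none
Why: diimide reduction is a concerted, metal-free syn transfer of H2 that is much faster for a monosubstituted terminal alkene than for the 1,2-disubstituted iodoalkene, so the propyl group should form without reduction of the C=C–I unit or loss of iodide.

Step 8
Reactants: 10 D-glutamic acid 5-methyl ester, (2R)-2-amino-5-methoxy-5-oxopentanoic acid
Product: 11 (2R)-2-hydroxy-5-methoxy-5-oxopentanoic acid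
Conditions: NaNO2, 1 M aq. H2SO4, 0 °C to rt; crude product used at once
Reagents that add atoms: water, O
Why: diazotisation of the α-amino acid, in which the diazonium ion is displaced by the neighbouring carboxylate to an α-lactone that water opens, two inversions giving overall retention, so the (R) centre of the D-amino acid becomes the (R)-α-hydroxy acid.

Step 9
Reactants: 11 (2R)-2-hydroxy-5-methoxy-5-oxopentanoic acid
Product: 13 (2R)-2-{[tert-butyl(dimethyl)silyl]oxy}-5-methoxy-5-oxopentanoic acid, via silyl ester 12 (not isolated)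
Conditions: TBSCl (2.2 equiv), imidazole (4.4 equiv), DMF, rt; then THF/H2O/AcOH (4:1:1), rt
Reagents that add atoms: tert-butyldimethylsilyl chloride, CC(C)(C)[Si](C)(C)Cl
Why: silylation of both OH and CO2H followed by selective hydrolysis of the labile silyl ester should leave the O-silyl acid with its stereocentre unaffected.

Step 10
Reactants: 9 (1S)-1-{(4R,5R)-5-[(E)-2-iodoethenyl]-2,2-dimethyl-1,3-dioxolan-4-yl}butan-1-ol; 13 (2R)-2-{[tert-butyl(dimethyl)silyl]oxy}-5-methoxy-5-oxopentanoic acid
Product: 14 1-[(1S)-1-{(4R,5R)-5-[(E)-2-iodoethenyl]-2,2-dimethyl-1,3-dioxolan-4-yl}butyl] 5-methyl (2R)-2-{[tert-butyl(dimethyl)silyl]oxy}pentanedioate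
Conditions: DIC (1.5 equiv), DMAP (0.5 equiv), CH2Cl2, 0 °C to rt
Reagents that add atoms: none
Why: Steglich esterification (carbodiimide activation, acyl transfer through the N-acylpyridinium ion) should acylate the hindered secondary alcohol with retention at both carbinol and α-silyloxy centres, because neither C–O bond is broken and the acid has no easy ketene pathway.

Step 11
Reactants: 14 1-[(1S)-1-{(4R,5R)-5-[(E)-2-iodoethenyl]-2,2-dimethyl-1,3-dioxolan-4-yl}butyl] 5-methyl (2R)-2-{[tert-butyl(dimethyl)silyl]oxy}pentanedioate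
Product: 15 (4R)-4-{[tert-butyl(dimethyl)silyl]oxy}-5-[(1S)-1-{(4R,5R)-5-[(E)-2-iodoethenyl]-2,2-dimethyl-1,3-dioxolan-4-yl}butoxy]-5-oxopentanoic acid
Conditions: Me3SnOH (5 equiv), 1,2-dichloroethane, 70 °C; then cold 0.5 M aq. HCl wash
Reagents that add atoms: trimethyltin hydroxide, C[Sn](C)(C)O
Why: trimethyltin hydroxide ester hydrolysis is governed by steric access, so the unhindered methyl ester should be cleaved in preference to the α-silyloxy ester of the hindered secondary alcohol, under near-neutral conditions that spare acetonide, silyl ether and iodoalkene.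

Step 12
Reactants: 15 (4R)-4-{[tert-butyl(dimethyl)silyl]oxy}-5-[(1S)-1-{(4R,5R)-5-[(E)-2-iodoethenyl]-2,2-dimethyl-1,3-dioxolan-4-yl}butoxy]-5-oxopentanoic acid
Product: 16 5-(1,3-dioxoisoindolin-2-yl) 1-[(1S)-1-{(4R,5R)-5-[(E)-2-iodoethenyl]-2,2-dimethyl-1,3-dioxolan-4-yl}butyl] (2R)-2-{[tert-butyl(dimethyl)silyl]oxy}pentanedioate
Conditions: N-hydroxyphthalimide (1.1 equiv), DIC (1.2 equiv), DMAP (5 mol %), CH2Cl2, rt
Reagents that add atoms: N-hydroxyphthalimide, O=C1c2ccccc2C(=O)N1O
Why: carbodiimide coupling converts the free acid into the redox-active N-acyloxyphthalimide ester, the latent form of the C4 radical.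

Step 13
Reactants: 16 5-(1,3-dioxoisoindolin-2-yl) 1-[(1S)-1-{(4R,5R)-5-[(E)-2-iodoethenyl]-2,2-dimethyl-1,3-dioxolan-4-yl}butyl] (2R)-2-{[tert-butyl(dimethyl)silyl]oxy}pentanedioate
Product: 17 (2R,5E,7R,8R,9S)-2-{[tert-butyl(dimethyl)silyl]oxy}-7,8-(isopropylidenedioxy)-9-propylnon-5-en-9-olide
Conditions: undivided cell, Mg anode, RVC cathode, NiCl2·6H2O (30 mol %), 2,2'-bipyridine (30 mol %), AgNO3 (0.3 equiv), LiCl, DMF, constant current, rt; 16 added by syringe pump to about 2 mM
Reagents that add atoms: none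
Why: Proposed new method: zerovalent nickel–bipyridine formed at the cathode should insert into the C5–I bond with retention of the (E) geometry, single-electron reduction of the N-acyloxyphthalimide (by low-valent nickel or at the silver-coated cathode) releases CO2 and phthalimide anion and leaves the primary C4 radical, this radical is captured by the alkenylnickel, and C(sp3)–C(sp2) reductive elimination from the trivalent alkyl(alkenyl)nickel forms C4–C5. The closest known reaction type is the intermolecular nickel-electrocatalysed decarboxylative alkenylation of redox-active esters with alkenyl iodides (Mg anode, silver-modified cathode); what is new is its use within one molecule to close a medium ring. The ten-membered lactone closes through an eleven-membered alkyl(alkenyl)nickelacycle that contracts by reductive elimination, so no exo or endo radical attack on carbon is involved. No stereocentre is created: the ring alkene inherits the (E) geometry of the iodide, and C2, C7, C8 and C9 are spectators. The step needs cyclisation to beat oligomerisation, hydrogen abstraction by the radical and protodeiodination; syringe-pump addition keeps 16 dilute, and the s-trans ester together with the trans-fused dioxolane on C7/C8 turns the two chain ends toward each other, the same pre-organisation that is relied on when this ring system is closed by metathesis. The silyl ether on O2 keeps a radical-accepting and reducible dienoate away from C4 until the ring is made.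

Step 14
Reactants: 17 (2R,5E,7R,8R,9S)-2-{[tert-butyl(dimethyl)silyl]oxy}-7,8-(isopropylidenedioxy)-9-propylnon-5-en-9-olide
Product: 18 (2R,5E,7R,8R,9S)-2-hydroxy-7,8-(isopropylidenedioxy)-9-propylnon-5-en-9-olide
Conditions: HF·pyridine, pyridine, THF, 0 °C to rt
Reagents that add atoms: none
Why: fluoride-mediated cleavage of the secondary silyl ether under buffered, weakly acidic conditions should open neither the lactone nor the acetonide.

Step 15
Reactants: 19 ethyl (E)-4-oxobut-2-enoate; 20 tert-butyl 2-(diethoxyphosphoryl)acetate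
Product: 21 1-tert-butyl 6-ethyl (2E,4E)-hexa-2,4-dienedioate
Conditions: NaH, THF, 0 °C; then 19, −78 to 0 °C
Reagents that add atoms: none
Why: Horner–Wadsworth–Emmons olefination of the enal with the stabilised phosphonate anion should give the new alkene (E) by equilibration of the adducts, so the (2E,4E)-diene diester results.

Step 16
Reactants: 21 1-tert-butyl 6-ethyl (2E,4E)-hexa-2,4-dienedioate
Product: 22 (2E,4E)-6-tert-butoxy-6-oxohexa-2,4-dienoic acid
Conditions: LiOH·H2O (1.05 equiv), THF/H2O (3:1), 0 °C; then 1 M aq. HCl to pH 3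
Reagents that add atoms: lithium hydroxide, [Li+].[OH-]
Why: saponification by acyl–oxygen cleavage takes the unhindered ethyl ester, while the tert-butyl ester resists hydroxide for steric reasons.

Step 17
Reactants: 18 (2R,5E,7R,8R,9S)-2-hydroxy-7,8-(isopropylidenedioxy)-9-propylnon-5-en-9-olide; 22 (2E,4E)-6-tert-butoxy-6-oxohexa-2,4-dienoic acid
Product: 23 1-tert-butyl 6-[(2R,5E,7R,8R,9S)-7,8-(isopropylidenedioxy)-9-propylnon-5-en-9-olid-2-yl] (2E,4E)-hexa-2,4-dienedioate
Conditions: DIC (1.5 equiv), DMAP (0.3 equiv), CH2Cl2, 0 °C to rt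
Reagents that add atoms: none
Why: Steglich esterification of the only free hydroxyl; C2 keeps its configuration because its C–O bond is not broken.

Step 18
Reactants: 23 1-tert-butyl 6-[(2R,5E,7R,8R,9S)-7,8-(isopropylidenedioxy)-9-propylnon-5-en-9-olid-2-yl] (2E,4E)-hexa-2,4-dienedioate
Product: 24 (2E,4E)-6-{[(2R,5E,7R,8S,9S)-7,8-dihydroxy-9-propylnon-5-en-9-olid-2-yl]oxy}-6-oxohexa-2,4-dienoic acid (CNP0476488.1)
Conditions: TFA/CH2Cl2/H2O (10:10:1), 0 °C to rt
Reagents that add atoms: none
Why: acidolysis, in which TFA ionises the tert-butyl ester (loss of 2-methylpropene) and hydrolyses the isopropylidene acetal in the same operation, while lactone, dienoate ester and allylic diol should survive; the C8 descriptor changes from R to S only through the change in CIP priorities.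

**Compound list**

1 | (4R,5R)-2,2-dimethyl-1,3-dioxolane-4,5-dimethanol, (−)-2,3-O-isopropylidene-D-threitol | OC[C@H]1OC(C)(C)O[C@@H]1CO | starting material
2 | [(4R,5R)-5-({[tert-butyl(dimethyl)silyl]oxy}methyl)-2,2-dimethyl-1,3-dioxolan-4-yl]methanol | CC(C)(C)[Si](C)(C)OC[C@H]1OC(C)(C)O[C@@H]1CO | intermediate
3 | (4S,5R)-5-({[tert-butyl(dimethyl)silyl]oxy}methyl)-2,2-dimethyl-1,3-dioxolane-4-carbaldehyde | CC(C)(C)[Si](C)(C)OC[C@H]1OC(C)(C)O[C@@H]1C=O | intermediate
4 | tert-butyl({(4R,5R)-5-[(E)-2-iodoethenyl]-2,2-dimethyl-1,3-dioxolan-4-yl}methoxy)dimethylsilane | CC(C)(C)[Si](C)(C)OC[C@H]1OC(C)(C)O[C@@H]1/C=C/I | intermediate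
5 | {(4R,5R)-5-[(E)-2-iodoethenyl]-2,2-dimethyl-1,3-dioxolan-4-yl}methanol | OC[C@H]1OC(C)(C)O[C@@H]1/C=C/I | intermediate
6 | (4S,5R)-5-[(E)-2-iodoethenyl]-2,2-dimethyl-1,3-dioxolane-4-carbaldehyde | O=C[C@H]1OC(C)(C)O[C@@H]1/C=C/I | intermediate
7 | (1S)-1-{(4R,5R)-5-[(E)-2-iodoethenyl]-2,2-dimethyl-1,3-dioxolan-4-yl}but-3-en-1-yl diisopinocampheylborinate | C=CC[C@H](OB([C@@H]2C[C@@H]3C[C@H]([C@H]2C)C3(C)C)[C@@H]2C[C@@H]3C[C@H]([C@H]2C)C3(C)C)[C@H]1OC(C)(C)O[C@@H]1/C=C/I | intermediate (not isolated)
8 | (1S)-1-{(4R,5R)-5-[(E)-2-iodoethenyl]-2,2-dimethyl-1,3-dioxolan-4-yl}but-3-en-1-ol | C=CC[C@H](O)[C@H]1OC(C)(C)O[C@@H]1/C=C/I | intermediate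
9 | (1S)-1-{(4R,5R)-5-[(E)-2-iodoethenyl]-2,2-dimethyl-1,3-dioxolan-4-yl}butan-1-ol | CCC[C@H](O)[C@H]1OC(C)(C)O[C@@H]1/C=C/I | intermediate
10 | D-glutamic acid 5-methyl ester, (2R)-2-amino-5-methoxy-5-oxopentanoic acid | N[C@H](CCC(=O)OC)C(=O)O | starting material
11 | (2R)-2-hydroxy-5-methoxy-5-oxopentanoic acid | O[C@H](CCC(=O)OC)C(=O)O | intermediate
12 | tert-butyldimethylsilyl (2R)-2-{[tert-butyl(dimethyl)silyl]oxy}-5-methoxy-5-oxopentanoate | CC(C)(C)[Si](C)(C)O[C@H](CCC(=O)OC)C(=O)O[Si](C)(C)C(C)(C)C | intermediate (not isolated)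
13 | (2R)-2-{[tert-butyl(dimethyl)silyl]oxy}-5-methoxy-5-oxopentanoic acid | CC(C)(C)[Si](C)(C)O[C@H](CCC(=O)OC)C(=O)O | intermediate
14 | 1-[(1S)-1-{(4R,5R)-5-[(E)-2-iodoethenyl]-2,2-dimethyl-1,3-dioxolan-4-yl}butyl] 5-methyl (2R)-2-{[tert-butyl(dimethyl)silyl]oxy}pentanedioate | CCC[C@H](OC(=O)[C@H](O[Si](C)(C)C(C)(C)C)CCC(=O)OC)[C@H]1OC(C)(C)O[C@@H]1/C=C/I | intermediate
15 | (4R)-4-{[tert-butyl(dimethyl)silyl]oxy}-5-[(1S)-1-{(4R,5R)-5-[(E)-2-iodoethenyl]-2,2-dimethyl-1,3-dioxolan-4-yl}butoxy]-5-oxopentanoic acid | CCC[C@H](OC(=O)[C@H](O[Si](C)(C)C(C)(C)C)CCC(=O)O)[C@H]1OC(C)(C)O[C@@H]1/C=C/I | intermediate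
16 | 5-(1,3-dioxoisoindolin-2-yl) 1-[(1S)-1-{(4R,5R)-5-[(E)-2-iodoethenyl]-2,2-dimethyl-1,3-dioxolan-4-yl}butyl] (2R)-2-{[tert-butyl(dimethyl)silyl]oxy}pentanedioate | CCC[C@H](OC(=O)[C@H](O[Si](C)(C)C(C)(C)C)CCC(=O)ON2C(=O)c3ccccc3C2=O)[C@H]1OC(C)(C)O[C@@H]1/C=C/I | intermediate
17 | (2R,5E,7R,8R,9S)-2-{[tert-butyl(dimethyl)silyl]oxy}-7,8-(isopropylidenedioxy)-9-propylnon-5-en-9-olide | CCC[C@@H]1OC(=O)[C@H](O[Si](C)(C)C(C)(C)C)CC/C=C/[C@H]2OC(C)(C)O[C@H]12 | intermediate
18 | (2R,5E,7R,8R,9S)-2-hydroxy-7,8-(isopropylidenedioxy)-9-propylnon-5-en-9-olide | CCC[C@@H]1OC(=O)[C@H](O)CC/C=C/[C@H]2OC(C)(C)O[C@H]12 | intermediate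
19 | ethyl (E)-4-oxobut-2-enoate | CCOC(=O)/C=C/C=O | starting material
20 | tert-butyl 2-(diethoxyphosphoryl)acetate | CCOP(=O)(CC(=O)OC(C)(C)C)OCC | starting material
21 | 1-tert-butyl 6-ethyl (2E,4E)-hexa-2,4-dienedioate | CCOC(=O)/C=C/C=C/C(=O)OC(C)(C)C | intermediate
22 | (2E,4E)-6-tert-butoxy-6-oxohexa-2,4-dienoic acid | OC(=O)/C=C/C=C/C(=O)OC(C)(C)C | intermediate
23 | 1-tert-butyl 6-[(2R,5E,7R,8R,9S)-7,8-(isopropylidenedioxy)-9-propylnon-5-en-9-olid-2-yl] (2E,4E)-hexa-2,4-dienedioate | CCC[C@@H]1OC(=O)[C@H](OC(=O)/C=C/C=C/C(=O)OC(C)(C)C)CC/C=C/[C@H]2OC(C)(C)O[C@H]12 | intermediate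
24 | (2E,4E)-6-{[(2R,5E,7R,8S,9S)-7,8-dihydroxy-9-propylnon-5-en-9-olid-2-yl]oxy}-6-oxohexa-2,4-dienoic acid (CNP0476488.1) | CCC[C@@H]1OC(=O)[C@H](OC(=O)/C=C/C=C/C(=O)O)CC/C=C/[C@@H](O)[C@@H]1O | target

**Step count and risks**

Total step count: 18. Longest linear sequence: 14 steps (steps 1–7, 10–14, 17, 18).

Steps most likely to fail:

1. Step 13 (proposed new method). Intermolecular coupling may outrun ring closure and give oligomers, or the C4 radical may be quenched by hydrogen abstraction and the alkenylnickel by protonation, so that 16 is consumed without ring formation. The fallback makes the same C4–C5 bond between two molecules, where the electrochemical coupling has direct precedent, and closes the ring at the ester instead. It sets out from acid 13 and alcohol 9 and comes back at lactone 17. Acid 13 is methylated (TMSCHN2, MeOH/toluene) to dimethyl (2R)-2-{[tert-butyl(dimethyl)silyl]oxy}pentanedioate F1. One equivalent of Me3SnOH should then cleave the unhindered ester remote from the silyloxy group to give (4R)-4-{[tert-butyl(dimethyl)silyl]oxy}-5-methoxy-5-oxopentanoic acid F2. N-Hydroxyphthalimide and DIC convert it into the redox-active ester F3. F3 and alcohol 9 are coupled under the intermolecular conditions (NiCl2·6H2O, 2,2'-bipyridine, AgNO3, Mg anode, RVC cathode, DMF) to methyl (2R,5E)-2-{[tert-butyl(dimethyl)silyl]oxy}-6-{(4R,5R)-5-[(1S)-1-hydroxybutyl]-2,2-dimethyl-1,3-dioxolan-4-yl}hex-5-enoate F4. LiOH (THF/H2O) gives the seco acid F5, and Shiina macrolactonisation (2-methyl-6-nitrobenzoic anhydride, DMAP, CH2Cl2, slow addition) should return lactone 17.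

2. Step 7. Diimide may also reduce the iodoalkene, or conversion may stall, leaving mixtures that are hard to separate. The mismatched allylation of step 6 is the other weak point of this pair, and the fallback removes both steps. It sets out from aldehyde 6 and comes back at alcohol 9. n-PrMgBr (THF, −78 °C) adds directly to 6 to give 9 together with its (1R)-epimer F6. The mixture is oxidised (Dess–Martin periodinane, CH2Cl2) to 1-{(4S,5R)-5-[(E)-2-iodoethenyl]-2,2-dimethyl-1,3-dioxolan-4-yl}butan-1-one F7. Corey–Bakshi–Shibata reduction ((R)-2-methyl-CBS-oxazaborolidine, catecholborane, toluene, −78 °C) should then set the carbinol centre under catalyst control and return 9.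

3. Step 3. The E/Z ratio of the iodo-olefination may erode with this α-alkoxy aldehyde, and a (Z)-iodide would be carried into the ring closure. The fallback replaces the chromium olefination by alkyne homologation and hydrometalation. It sets out from aldehyde 3 and comes back at vinyl iodide 4. Ohira–Bestmann homologation (dimethyl (1-diazo-2-oxopropyl)phosphonate, K2CO3, MeOH) gives tert-butyl{[(4R,5R)-5-ethynyl-2,2-dimethyl-1,3-dioxolan-4-yl]methoxy}dimethylsilane F8. Hydrozirconation with Cp2Zr(H)Cl (THF, rt) gives the (E)-alkenylzirconocene chloride F9 by syn addition, and without isolation iodinolysis (I2, 0 °C) should return 4 as the (E) isomer only.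

**Further compounds**

F1 | step 13 | dimethyl (2R)-2-{[tert-butyl(dimethyl)silyl]oxy}pentanedioate | CC(C)(C)[Si](C)(C)O[C@H](CCC(=O)OC)C(=O)OC
F2 | step 13 | (4R)-4-{[tert-butyl(dimethyl)silyl]oxy}-5-methoxy-5-oxopentanoic acid | CC(C)(C)[Si](C)(C)O[C@H](CCC(=O)O)C(=O)OC
F3 | step 13 | 5-(1,3-dioxoisoindolin-2-yl) 1-methyl (2R)-2-{[tert-butyl(dimethyl)silyl]oxy}pentanedioate | CC(C)(C)[Si](C)(C)O[C@H](CCC(=O)ON1C(=O)c2ccccc2C1=O)C(=O)OC
F4 | step 13 | methyl (2R,5E)-2-{[tert-butyl(dimethyl)silyl]oxy}-6-{(4R,5R)-5-[(1S)-1-hydroxybutyl]-2,2-dimethyl-1,3-dioxolan-4-yl}hex-5-enoate | CCC[C@H](O)[C@H]1OC(C)(C)O[C@@H]1/C=C/CC[C@@H](O[Si](C)(C)C(C)(C)C)C(=O)OC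
F5 | step 13 | (2R,5E)-2-{[tert-butyl(dimethyl)silyl]oxy}-6-{(4R,5R)-5-[(1S)-1-hydroxybutyl]-2,2-dimethyl-1,3-dioxolan-4-yl}hex-5-enoic acid | CCC[C@H](O)[C@H]1OC(C)(C)O[C@@H]1/C=C/CC[C@@H](O[Si](C)(C)C(C)(C)C)C(=O)O
F6 | step 7 | (1R)-1-{(4R,5R)-5-[(E)-2-iodoethenyl]-2,2-dimethyl-1,3-dioxolan-4-yl}butan-1-ol | CCC[C@@H](O)[C@H]1OC(C)(C)O[C@@H]1/C=C/I
F7 | step 7 | 1-{(4S,5R)-5-[(E)-2-iodoethenyl]-2,2-dimethyl-1,3-dioxolan-4-yl}butan-1-one | CCCC(=O)[C@H]1OC(C)(C)O[C@@H]1/C=C/I
F8 | step 3 | tert-butyl{[(4R,5R)-5-ethynyl-2,2-dimethyl-1,3-dioxolan-4-yl]methoxy}dimethylsilane | CC(C)(C)[Si](C)(C)OC[C@H]1OC(C)(C)O[C@@H]1C#C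
F9 | step 3 | chlorobis(cyclopentadienyl){(E)-2-[(4R,5R)-5-({[tert-butyl(dimethyl)silyl]oxy}methyl)-2,2-dimethyl-1,3-dioxolan-4-yl]ethenyl}zirconium | Cl[Zr](/C=C/[C@H]1OC(C)(C)O[C@@H]1CO[Si](C)(C)C(C)(C)C)(C1C=CC=C1)C1C=CC=C1
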